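The easy step comes first: at 120 s the ochre run has lost 26.8% of its Z and the blue run 34.4%, and the reckoning for the new flask starts from these two losses, taken at equal time.

the same everywhere: Z 0.80 M; L 100 mM (held)

|  | E | remark | time |
|---|---|---|---|
| ochre | 6.7 mol% | run made earlier |  |
| blue | 11 mol% | run made earlier |  |
| flask | 4.8 mol% |  | 2.5 min |

- ochre (time / s: D / %, Z / %): 25.0: 3.6, 94.7; 50.0: 8.1, 90.9; 80.0: 15.4, 83.2; 90.0: 15.8, 79.2; 120: 19.3, 73.2
- blue (time / s: D / %, Z / %): 10.0: 1.1, 96.1; 30.0: 4.8, 93.1; 60.0: 13.6, 84.7; 80.0: 17.5, 77.7; 120: 24.0, 65.6

(each reading ± 1 percentage point)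

- D at 2.5 min, in percent of the Z charged
- the change that raises the amount of D at 2.5 min, in percent of the Z charged most ("none" if none brings more than 2 percentage points) (beta / epsilon / eta / none)
- amount of D at 2.5 min, in percent of the Z charged, after beta

- beta: doubling the amount of E, all else as stated
- epsilon: doubling the transfer coefficient of L, all else as stated
- eta: doubling the saturation concentration of L, all else as stated

- what was read earlier has a scatter of 1 percentage point, one standard deviation
- at the start none of L is in solution

So 1.64 times the loading of E brought 1.28 times the loss; a loss proportional to E would stand at 44.0% in the blue run, and that misses the reading by 9.6 percentage points, against a scatter of 1 point per reading. The number to carry is the loading exponent n, the apparent order in E: the logarithm of the ratio of Z lost at equal time, divided by the logarithm of the ratio of loadings. It reads 0.504.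

Both runs lose Z fairly evenly with time, so the ochre loss, scaled by the loading to the power n and by the time, gives the new flask 28.3% lost at 2.5 min. In the ochre run, at a similar loss, D stood at 0.720 of the Z lost, so I reckon 20.4% of D in the flask. Doubling E multiplies the loss by 1.42, to 40.2%, and with the blue share of 0.698 D comes to 28.0%. Since n stays below one, the supply of L shares the rate with E, and I choose eta.

The forecast gives 20% (from 17.5% to 22.5%), 26% after beta, which is lower than my figure, and eta, holding that “gas-liquid transfer of L partly limits the rate”.

The flask gives 21.9% of D and 27.2% after beta, and the best change is eta, with 17 points against 5.3 points for beta, under these steps: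

    L ⇌ X, rate k1*(csat - [X]) (kL = 0.0389 s⁻¹)
    Z + X + E → E + D (k = 1.06 M⁻² s⁻¹)
    Z + D → Q (k = 0.00176 M⁻¹ s⁻¹)
    D + E ⇌ G + E, rate k4*[E]*[D] forward; the back reaction follows from the equilibrium constant (K = 2.90, k = 0.0534 M⁻¹ s⁻¹)

At 2.50 min the flask holds 71.0% of its Z, a loss of 29.0% against the 28.3% reckoned with n. Put to the same flask read at 1.0 min, n and the ochre loss give 11.3% lost, and that flask holds 90% of its Z, a loss of 10.0%.

The numbers in the tables were computed from invented constants; noise was put on by code.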